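**Retrosynthetic overview**
1. The Z-p-coumarate on O19 is cut by Still–Gennari olefination of a C19 phosphonoacetate; the C12–C13 bond is cut to a C12 iodide and buta-1,3-dien-2-ylmagnesium chloride; C12 comes from a C11 aldehyde.
2. The 7α,8α-diol comes from OsO4 on a Δ7 alkene; ring B is formed second, by proton-initiated cation–olefin closure (C9–C10 bond) from the C1=C10 alkene onto the E-C8=C9 allylic acetate.
3. Ring A is formed first. The strategy rests on the quaternary C4 of ring A (C1–C5, C10), which carries the C18 methyl and the oxidised C19 carbon next to C5–H: this is the pattern of a 2-methylacrolein Diels–Alder adduct, so C4–C5 and C2–C3 are cut.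
4. The triene precursor comes from geranyl acetate in three steps (allylic oxidation, MnO2, Wittig methylenation).

Key step: step 4

Remark: labdane numbering (C1–C20) is used for every intermediate; β is the face of the C20 methyl, α the opposite face.
Assumption: chloroprene (stabilised solution), bis(2,2,2-trifluoroethyl)phosphonoacetic acid and 4-(tert-butyldimethylsilyloxy)benzaldehyde are bought.
Assumption: the (S)-configured oxazaborolidinium salt is taken to expose the Re face of the α-carbon of bound 2-methylacrolein; if the sense of induction proves opposite, the (R)-catalyst is used in the same way.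

**Route**

Step 1
Reactants: 1 geranyl acetate
Product: 2 (2E,6E)-8-hydroxy-3,7-dimethylocta-2,6-dien-1-yl acetate
Conditions: SeO2 (cat.), t-BuOOH (70% aq.), salicylic acid (cat.), CH2Cl2, rt
Reagents that add atoms: SeO2, O=[Se]=O (catalytic oxygen carrier); tert-butyl hydroperoxide, CC(C)(C)OO
Why: SeO2 allylic oxidation (ene reaction, then [2,3]-sigmatropic shift) should hydroxylate the E-methyl of the electron-rich terminal alkene, the C2 alkene being deactivated by the allylic acetate; any enal 3 formed by over-oxidation is carried into step 2.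

Step 2
Reactants: 2 (2E,6E)-8-hydroxy-3,7-dimethylocta-2,6-dien-1-yl acetate
Product: 3 (2E,6E)-3,7-dimethyl-8-oxoocta-2,6-dien-1-yl acetate
Conditions: MnO2 (activated, excess), CH2Cl2, rt
Reagents that add atoms: none
Why: MnO2 oxidises allylic alcohols selectively to enals and should leave the acetate and the alkene geometry untouched.

Step 3
Reactants: 3 (2E,6E)-3,7-dimethyl-8-oxoocta-2,6-dien-1-yl acetate
Product: 4 (2E,6E)-3,7-dimethylnona-2,6,8-trien-1-yl acetate
Conditions: Ph3PCH3Br, KN(SiMe3)2, THF, −78 → 0 °C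
Reagents that add atoms: methyltriphenylphosphonium bromide, C[P+](c1ccccc1)(c1ccccc1)c1ccccc1.[Br-]
Why: Wittig methylenation of the enal is much faster than attack of the ylide on the acetate and keeps the E trisubstituted alkene, giving the (E)-1-alkyl-2-methylbutadiene terminus.

Step 4
Reactants: 4 (2E,6E)-3,7-dimethylnona-2,6,8-trien-1-yl acetate; 5 2-methylacrolein
Product: 6 (2E)-5-[(1R,6S)-6-formyl-2,6-dimethylcyclohex-2-en-1-yl]-3-methylpent-2-en-1-yl acetate
Conditions: (S)-3,3-diphenyl-1-(2-methylphenyl)tetrahydro-1H,3H-pyrrolo[1,2-c][1,3,2]oxazaborole (C24H24BNO, 20 mol %), (CF3SO2)2NH (17 mol %), CH2Cl2, −78 → −40 °C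
Reagents that add atoms: none
Why: The N-protonated oxazaborolidine binds the formyl oxygen of s-trans 2-methylacrolein, and the diene adds in an asynchronous concerted [4+2] in which the unsubstituted terminus C2 bonds ahead to the β-carbon C3 while C5 closes onto the α-carbon C4; the closest known reaction type is the oxazaborolidinium-catalysed Diels–Alder reaction of 2-methylacrolein with acyclic dienes. Ring A (C1–C5, C10) closes by this intermolecular [4+2], suprafacial on both partners, and keeps the C1=C10 alkene for the later cationic closure. C4 is set by the catalyst, which is expected to leave the Re face of the α-carbon open. C5 is set relative to C4 by the E geometry of the C5=C10 terminus together with formyl-endo approach, which places CHO (the future C19) cis to the C6 chain. The step needs ortho regioselectivity, which the 1-alkyl terminus should secure over the weaker opposing effect of the 2-methyl group, as in additions to 1-vinylcyclohexenes, and it needs formyl-endo selectivity, expected for a Lewis-acid-bound enal meeting an acyclic E-diene that has no bridging CH2 to clash with the α-methyl group. The isolated trisubstituted alkene next to the acetate is not a diene and should stay out of the reaction.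

Step 5
Reactants: 6 (2E)-5-[(1R,6S)-6-formyl-2,6-dimethylcyclohex-2-en-1-yl]-3-methylpent-2-en-1-yl acetate
Product: 7 (2E)-5-[(1R,6S)-6-(hydroxymethyl)-2,6-dimethylcyclohex-2-en-1-yl]-3-methylpent-2-en-1-yl acetate
Conditions: NaBH4, THF–MeOH, 0 °C
Reagents that add atoms: none
Why: Borohydride reduction of the neopentyl aldehyde is chemoselective at 0 °C and touches neither the acetate nor the stereocentres.

Step 6
Reactants: 7 (2E)-5-[(1R,6S)-6-(hydroxymethyl)-2,6-dimethylcyclohex-2-en-1-yl]-3-methylpent-2-en-1-yl acetate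
Product: 8 [(1S,2R)-2-[(3E)-5-acetoxy-3-methylpent-3-en-1-yl]-1,3-dimethylcyclohex-3-en-1-yl]methyl pivalate
Conditions: PivCl, pyridine, DMAP (cat.), CH2Cl2, 0 °C → rt
Reagents that add atoms: pivaloyl chloride, CC(C)(C)C(Cl)=O
Why: DMAP-catalysed acylation gives a C19 pivalate that is orthogonal to the C11 acetate and should survive the strong acid of the next step.

Step 7
Reactants: 8 [(1S,2R)-2-[(3E)-5-acetoxy-3-methylpent-3-en-1-yl]-1,3-dimethylcyclohex-3-en-1-yl]methyl pivalate
Product: 9 11-acetoxy-19-pivaloyloxy-12,13,14,15,16-pentanorlabd-7-ene (5α-H; 9β-CH2OAc; 10β-Me; 4β-CH2OPiv)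
Conditions: FSO3H (5 equiv), 2-nitropropane, −78 °C; Et3N quench
Reagents that add atoms: none
Why: In this proton-initiated cation–olefin cyclisation of a monocyclofarnesyl-type acetate, Markovnikov protonation at C1 gives the tertiary C10 cation, which C9 of the E alkene captures through a chair-like transition state with the C6 chain equatorial, so that H5 relays to the trans ring fusion (10β-Me) and the E geometry to 9β-CH2OAc, and loss of H7 from the C8 cation should give the Δ7 alkene.

Step 8
Reactants: 9 11-acetoxy-19-pivaloyloxy-12,13,14,15,16-pentanorlabd-7-ene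
Product: 10 11-acetoxy-19-pivaloyloxy-12,13,14,15,16-pentanorlabdane-7α,8α-diol
Conditions: OsO4 (5 mol %), N-methylmorpholine N-oxide, acetone–H2O, rt
Reagents that add atoms: OsO4, O=[Os](=O)(=O)=O (catalytic oxygen carrier); N-methylmorpholine N-oxide, C[N+]1([O-])CCOCC1
Why: Catalytic syn-dihydroxylation should take place on the α face, opposite the axial 10β-methyl, and so sets 7α-OH and 8α-OH together.

Step 9
Reactants: 10 11-acetoxy-19-pivaloyloxy-12,13,14,15,16-pentanorlabdane-7α,8α-diol
Product: 11 11-acetoxy-7α,8α-isopropylidenedioxy-19-pivaloyloxy-12,13,14,15,16-pentanorlabdane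
Conditions: 2,2-dimethoxypropane, pyridinium p-toluenesulfonate (cat.), CH2Cl2, rt
Reagents that add atoms: 2,2-dimethoxypropane, COC(C)(C)OC
Why: Transacetalisation across the cis (axial/equatorial) diol gives the acetonide, which masks both hydroxyls and later blocks retro-aldol opening at the C11 aldehyde stage.

Step 10
Reactants: 11 11-acetoxy-7α,8α-isopropylidenedioxy-19-pivaloyloxy-12,13,14,15,16-pentanorlabdane
Product: 12 7α,8α-isopropylidenedioxy-19-pivaloyloxy-12,13,14,15,16-pentanorlabdan-11-ol
Conditions: K2CO3, MeOH, 0 °C → rt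
Reagents that add atoms: none
Why: Base-catalysed methanolysis cleaves the primary acetate far faster than the neopentyl pivalate.

Step 11
Reactants: 12 7α,8α-isopropylidenedioxy-19-pivaloyloxy-12,13,14,15,16-pentanorlabdan-11-ol
Product: 13 7α,8α-isopropylidenedioxy-19-pivaloyloxy-12,13,14,15,16-pentanorlabdan-11-al
Conditions: Dess–Martin periodinane, NaHCO3, CH2Cl2, 0 °C → rt
Reagents that add atoms: none
Why: Buffered Dess–Martin oxidation gives the hindered aldehyde under neutral conditions, so C9 should not epimerise.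

Step 12
Reactants: 13 7α,8α-isopropylidenedioxy-19-pivaloyloxy-12,13,14,15,16-pentanorlabdan-11-al
Product: 14 7α,8α-isopropylidenedioxy-19-pivaloyloxy-13,14,15,16-tetranorlabd-11-ene
Conditions: Ph3PCH3Br, KN(SiMe3)2, THF, 0 °C → rt
Reagents that add atoms: methyltriphenylphosphonium bromide, C[P+](c1ccccc1)(c1ccccc1)c1ccccc1.[Br-]
Why: Wittig methylenation adds C12; the equatorial C9 substituent is the stable configuration, and the equatorial C8–O bond is poorly aligned for E1cB loss from the enolate.

Step 13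
Reactants: 14 7α,8α-isopropylidenedioxy-19-pivaloyloxy-13,14,15,16-tetranorlabd-11-ene
Product: 16 7α,8α-isopropylidenedioxy-19-pivaloyloxy-13,14,15,16-tetranorlabdan-12-ol, via B-alkyl-9-borabicyclononane adduct 15 (not isolated)
Conditions: 9-BBN, THF, rt → 50 °C; then NaOH (aq.), H2O2, 0 °C
Reagents that add atoms: hydrogen peroxide, OO
Why: Anti-Markovnikov hydroboration of the monosubstituted alkene followed by oxidation with retention should give the primary C12 alcohol, the hindered pivalate surviving the brief basic oxidation.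

Step 14
Reactants: 16 7α,8α-isopropylidenedioxy-19-pivaloyloxy-13,14,15,16-tetranorlabdan-12-ol
Product: 17 12-iodo-7α,8α-isopropylidenedioxy-19-pivaloyloxy-13,14,15,16-tetranorlabdane
Conditions: I2, PPh3, imidazole, CH2Cl2, 0 °C → rt
Reagents that add atoms: iodine, II
Why: Appel-type iodination proceeds by SN2 displacement of the alkoxyphosphonium at the unhindered primary C12.

Step 15
Reactants: 18 chloroprene
Product: 19 buta-1,3-dien-2-ylmagnesium chloride (THF solution)
Conditions: Mg, ZnCl2 (cat.), BrCH2CH2Br (cat.), THF, reflux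
Reagents that add atoms: magnesium, [Mg]
Why: Magnesium insertion into the vinylic C–Cl bond of chloroprene in THF is the established preparation of this Grignard reagent.

Step 16
Reactants: 17 12-iodo-7α,8α-isopropylidenedioxy-19-pivaloyloxy-13,14,15,16-tetranorlabdane; 19 buta-1,3-dien-2-ylmagnesium chloride
Product: 20 7α,8α-isopropylidenedioxylabda-13(16),14-dien-19-yl pivalate
Conditions: Li2CuCl4 (5 mol %), THF, −20 → 0 °C
Reagents that add atoms: none
Why: Copper-catalysed cross-coupling of a primary alkyl iodide with the dienyl Grignard reagent forms C12–C13 at the metal-bearing carbon and keeps the 1,3-diene, while the hindered pivalate and the acetonide should be inert at this temperature.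

Step 17
Reactants: 20 7α,8α-isopropylidenedioxylabda-13(16),14-dien-19-yl pivalate
Product: 21 7α,8α-isopropylidenedioxylabda-13(16),14-dien-19-ol
Conditions: i-Bu2AlH, CH2Cl2, −78 °C; aq. potassium sodium tartrate
Reagents that add atoms: none
Why: Reductive cleavage of the pivalate frees the C19 alcohol without affecting the diene or the acetonide.

Step 18
Reactants: 21 7α,8α-isopropylidenedioxylabda-13(16),14-dien-19-ol; 22 bis(2,2,2-trifluoroethyl)phosphonoacetic acid
Product: 23 7α,8α-isopropylidenedioxylabda-13(16),14-dien-19-yl [bis(2,2,2-trifluoroethoxy)phosphoryl]acetate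
Conditions: DCC, DMAP (cat.), CH2Cl2, 0 °C → rt
Reagents that add atoms: none
Why: Steglich esterification of the activated phosphonoacetic acid should acylate even the axial neopentyl C19 alcohol.

Step 19
Reactants: 23 7α,8α-isopropylidenedioxylabda-13(16),14-dien-19-yl [bis(2,2,2-trifluoroethoxy)phosphoryl]acetate; 24 4-(tert-butyldimethylsilyloxy)benzaldehyde
Product: 25 7α,8α-isopropylidenedioxylabda-13(16),14-dien-19-yl (Z)-3-[4-(tert-butyldimethylsilyloxy)phenyl]prop-2-enoate
Conditions: KN(SiMe3)2, 18-crown-6, THF, −78 °C, dark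
Reagents that add atoms: none
Why: In the Still–Gennari olefination the electron-poor phosphonate and the dissociated potassium counter-ion make elimination faster than equilibration of the adducts, so the kinetic syn adduct should give the Z-enoate.

Step 20
Reactants: 25 7α,8α-isopropylidenedioxylabda-13(16),14-dien-19-yl (Z)-3-[4-(tert-butyldimethylsilyloxy)phenyl]prop-2-enoate
Product: 26 7α,8α-dihydroxylabda-13(16),14-dien-19-yl (Z)-3-[4-(tert-butyldimethylsilyloxy)phenyl]prop-2-enoate
Conditions: AcOH–H2O–THF (4:1:1), 45 °C, dark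
Reagents that add atoms: none
Why: Mild acid hydrolysis of the acetonide frees the diol, while the aryl silyl ether, the 2-substituted diene and the Z-enoate are expected to tolerate aqueous acetic acid.

Step 21
Reactants: 26 7α,8α-dihydroxylabda-13(16),14-dien-19-yl (Z)-3-[4-(tert-butyldimethylsilyloxy)phenyl]prop-2-enoate
Product: 27 7α,8α-dihydroxylabda-13(16),14-dien-19-yl (Z)-3-(4-hydroxyphenyl)prop-2-enoate (CNP0254560.1)
Conditions: KHF2, MeOH, rt, dark
Reagents that add atoms: none
Why: Bifluoride cleaves the aryl silyl ether selectively under near-neutral conditions, so no free phenoxide is present to isomerise the Z-enoate or cleave the ester.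

**Compound list**
1 | geranyl acetate | CC(C)=CCC/C(C)=C/COC(C)=O | starting material
2 | (2E,6E)-8-hydroxy-3,7-dimethylocta-2,6-dien-1-yl acetate | OC/C(C)=C/CC/C(C)=C/COC(C)=O | intermediate
3 | (2E,6E)-3,7-dimethyl-8-oxoocta-2,6-dien-1-yl acetate | O=C/C(C)=C/CC/C(C)=C/COC(C)=O | intermediate
4 | (2E,6E)-3,7-dimethylnona-2,6,8-trien-1-yl acetate (Diels–Alder precursor) | C=C/C(C)=C/CC/C(C)=C/COC(C)=O | intermediate
5 | 2-methylacrolein | CC(=C)C=O | starting material
6 | (2E)-5-[(1R,6S)-6-formyl-2,6-dimethylcyclohex-2-en-1-yl]-3-methylpent-2-en-1-yl acetate (ring A aldehyde, CHO cis to the side chain) | CC(=O)OC/C=C(\C)CC[C@H]1[C@@](C)(C=O)CCC=C1C | intermediate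
7 | (2E)-5-[(1R,6S)-6-(hydroxymethyl)-2,6-dimethylcyclohex-2-en-1-yl]-3-methylpent-2-en-1-yl acetate | CC(=O)OC/C=C(\C)CC[C@H]1[C@@](C)(CO)CCC=C1C | intermediate
8 | [(1S,2R)-2-[(3E)-5-acetoxy-3-methylpent-3-en-1-yl]-1,3-dimethylcyclohex-3-en-1-yl]methyl pivalate | CC(=O)OC/C=C(\C)CC[C@H]1[C@@](C)(COC(=O)C(C)(C)C)CCC=C1C | intermediate
9 | 11-acetoxy-19-pivaloyloxy-12,13,14,15,16-pentanorlabd-7-ene (trans-decalin, 5α-H, 9β-CH2OAc, 10β-Me, 4β-CH2OPiv) | CC(=O)OC[C@H]1C(C)=CC[C@H]2[C@@](C)(COC(=O)C(C)(C)C)CCC[C@@]21C | intermediate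
10 | 11-acetoxy-19-pivaloyloxy-12,13,14,15,16-pentanorlabdane-7α,8α-diol | CC(=O)OC[C@H]1[C@](C)(O)[C@H](O)C[C@H]2[C@@](C)(COC(=O)C(C)(C)C)CCC[C@@]21C | intermediate
11 | 11-acetoxy-7α,8α-isopropylidenedioxy-19-pivaloyloxy-12,13,14,15,16-pentanorlabdane | CC(=O)OC[C@H]1[C@]3(C)OC(C)(C)O[C@@H]3C[C@H]2[C@@](C)(COC(=O)C(C)(C)C)CCC[C@@]21C | intermediate
12 | 7α,8α-isopropylidenedioxy-19-pivaloyloxy-12,13,14,15,16-pentanorlabdan-11-ol | OC[C@H]1[C@]3(C)OC(C)(C)O[C@@H]3C[C@H]2[C@@](C)(COC(=O)C(C)(C)C)CCC[C@@]21C | intermediate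
13 | 7α,8α-isopropylidenedioxy-19-pivaloyloxy-12,13,14,15,16-pentanorlabdan-11-al | O=C[C@H]1[C@]3(C)OC(C)(C)O[C@@H]3C[C@H]2[C@@](C)(COC(=O)C(C)(C)C)CCC[C@@]21C | intermediate
14 | 7α,8α-isopropylidenedioxy-19-pivaloyloxy-13,14,15,16-tetranorlabd-11-ene | C=C[C@H]1[C@]3(C)OC(C)(C)O[C@@H]3C[C@H]2[C@@](C)(COC(=O)C(C)(C)C)CCC[C@@]21C | intermediate
15 | 9-(C12-alkyl)-9-borabicyclo[3.3.1]nonane adduct of 14 | C1CCC2CCCC1B2CC[C@H]1[C@]3(C)OC(C)(C)O[C@@H]3C[C@H]2[C@@](C)(COC(=O)C(C)(C)C)CCC[C@@]21C | intermediate
16 | 7α,8α-isopropylidenedioxy-19-pivaloyloxy-13,14,15,16-tetranorlabdan-12-ol | OCC[C@H]1[C@]3(C)OC(C)(C)O[C@@H]3C[C@H]2[C@@](C)(COC(=O)C(C)(C)C)CCC[C@@]21C | intermediate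
17 | 12-iodo-7α,8α-isopropylidenedioxy-19-pivaloyloxy-13,14,15,16-tetranorlabdane | ICC[C@H]1[C@]3(C)OC(C)(C)O[C@@H]3C[C@H]2[C@@](C)(COC(=O)C(C)(C)C)CCC[C@@]21C | intermediate
18 | chloroprene (2-chlorobuta-1,3-diene) | C=CC(Cl)=C | starting material
19 | buta-1,3-dien-2-ylmagnesium chloride | C=CC(=C)[Mg]Cl | intermediate
20 | 7α,8α-isopropylidenedioxylabda-13(16),14-dien-19-yl pivalate | C=CC(=C)CC[C@H]1[C@]3(C)OC(C)(C)O[C@@H]3C[C@H]2[C@@](C)(COC(=O)C(C)(C)C)CCC[C@@]21C | intermediate
21 | 7α,8α-isopropylidenedioxylabda-13(16),14-dien-19-ol | C=CC(=C)CC[C@H]1[C@]3(C)OC(C)(C)O[C@@H]3C[C@H]2[C@@](C)(CO)CCC[C@@]21C | intermediate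
22 | bis(2,2,2-trifluoroethyl)phosphonoacetic acid | OC(=O)CP(=O)(OCC(F)(F)F)OCC(F)(F)F | starting material
23 | 7α,8α-isopropylidenedioxylabda-13(16),14-dien-19-yl [bis(2,2,2-trifluoroethoxy)phosphoryl]acetate | C=CC(=C)CC[C@H]1[C@]3(C)OC(C)(C)O[C@@H]3C[C@H]2[C@@](C)(COC(=O)CP(=O)(OCC(F)(F)F)OCC(F)(F)F)CCC[C@@]21C | intermediate
24 | 4-(tert-butyldimethylsilyloxy)benzaldehyde | O=Cc1ccc(O[Si](C)(C)C(C)(C)C)cc1 | starting material
25 | 7α,8α-isopropylidenedioxylabda-13(16),14-dien-19-yl (Z)-3-[4-(tert-butyldimethylsilyloxy)phenyl]prop-2-enoate | C=CC(=C)CC[C@H]1[C@]3(C)OC(C)(C)O[C@@H]3C[C@H]2[C@@](C)(COC(=O)/C=C\c4ccc(O[Si](C)(C)C(C)(C)C)cc4)CCC[C@@]21C | intermediate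
26 | 7α,8α-dihydroxylabda-13(16),14-dien-19-yl (Z)-3-[4-(tert-butyldimethylsilyloxy)phenyl]prop-2-enoate | C=CC(=C)CC[C@H]1[C@](C)(O)[C@H](O)C[C@H]2[C@@](C)(COC(=O)/C=C\c3ccc(O[Si](C)(C)C(C)(C)C)cc3)CCC[C@@]21C | intermediate
27 | 7α,8α-dihydroxylabda-13(16),14-dien-19-yl (Z)-3-(4-hydroxyphenyl)prop-2-enoate (CNP0254560.1) | C=CC(=C)CC[C@H]1[C@](C)(O)[C@H](O)C[C@H]2[C@@](C)(COC(=O)/C=C\c3ccc(O)cc3)CCC[C@@]21C | target

**Step count**
Total: 21 steps. Longest linear sequence: 20 steps (steps 1–14 and 16–21); step 15 is a one-step side branch.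

**Steps most likely to fail**

Step 4. The internal C10 methyl crowds the bond-forming terminus, so enantioface discrimination by the catalyst (and the formyl-endo preference) may be incomplete, giving material of low enantiomeric purity; a minor share of adduct with reversed orientation would be removed by chromatography. Fallback, setting out from 4 and 5 and coming back at 6: the cycloaddition is run without asymmetric induction (MeAlCl2, CH2Cl2, −78 °C) to give the racemic formyl-endo aldehyde F1. Condensation with (1R,2R)-N,N'-dimethyl-1,2-diphenylethane-1,2-diamine (Et2O, 4 Å molecular sieves) should give two diastereomeric imidazolidines, the aminal of the (4S,5R) aldehyde F2 and the aminal of the enantiomeric aldehyde F3, to be separated on triethylamine-deactivated silica. Two-phase hydrolysis of F2 (aqueous oxalic acid, Et2O) returns enantiopure 6 and the diamine.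

Step 7. The free C10 cation may lose H5 reversibly towards the tetrasubstituted C5=C10 alkene (erosion of the C4/C5 relationship), may suffer a 1,2-hydride shift, the allylic acetate may ionise, and proton loss from C8 may give alkene isomers. Fallback, setting out from 8 and coming back at 9: a mercurinium-initiated closure with the divalent mercury salt Hg(OTf)2 as its N,N-dimethylaniline complex (MeNO2, −20 °C; then aq. NaCl). Here C9 opens the bridged mercurinium ion anti without a free cation next to C5–H and should give the 1β-chloromercurio bicycle F4. Radical demercuration of F4 (Bu3SnH, azobisisobutyronitrile, toluene, rt → 60 °C) then gives 9.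

Step 16. The dienyl Grignard reagent may reduce or eliminate the iodide, attack the pivalate, or couple through its allenyl-type terminus. Fallback, setting out from 17 and coming back at 20: displacement of the iodide with lithium acetylide–ethylenediamine complex (LiC≡CH·H2NCH2CH2NH2, DMSO, rt) to the terminal alkyne 7α,8α-isopropylidenedioxy-19-pivaloyloxy-15,16-dinorlabd-13-yne F5. Ethylene–alkyne cross enyne metathesis of F5 (ethylene 1 atm, second-generation Grubbs catalyst (H2IMes)(PCy3)Cl2Ru=CHPh, CH2Cl2, 40 °C) then converts the alkyne into the 2-substituted buta-1,3-diene 20.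

**Further compounds**
F1 | step 4 | racemic 5-(6-formyl-2,6-dimethylcyclohex-2-en-1-yl)-3-methylpent-2-en-1-yl acetate (2E; CHO cis to the side chain) | CC(=O)OC/C=C(\C)CCC1C(C)(C=O)CCC=C1C
F2 | step 4 | (4R,5R)-1,3-dimethyl-4,5-diphenylimidazolidin-2-yl aminal of 6 | CC(=O)OC/C=C(\C)CC[C@H]1[C@@](C)(C2N(C)[C@H](c3ccccc3)[C@@H](c3ccccc3)N2C)CCC=C1C
F3 | step 4 | (4R,5R)-1,3-dimethyl-4,5-diphenylimidazolidin-2-yl aminal of the enantiomer of 6 | CC(=O)OC/C=C(\C)CC[C@@H]1[C@](C)(C2N(C)[C@H](c3ccccc3)[C@@H](c3ccccc3)N2C)CCC=C1C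
F4 | step 7 | 11-acetoxy-1β-chloromercurio-19-pivaloyloxy-12,13,14,15,16-pentanorlabd-7-ene | CC(=O)OC[C@H]1C(C)=CC[C@H]2[C@@](C)(COC(=O)C(C)(C)C)CC[C@@H]([Hg]Cl)[C@@]21C
F5 | step 16 | 7α,8α-isopropylidenedioxy-19-pivaloyloxy-15,16-dinorlabd-13-yne | C#CCC[C@H]1[C@]3(C)OC(C)(C)O[C@@H]3C[C@H]2[C@@](C)(COC(=O)C(C)(C)C)CCC[C@@]21C
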